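The rate constants were set for the occasion; the result is computed.

I began with the easy step, the death of the free catalyst, a plain exponential with a lifetime of 10.8 s.

    reagent + second catalyst + intermediate → second catalyst + target (k1 = 2470 M⁻² s⁻¹)
    free catalyst → spent catalyst (k2 = 0.0929 s⁻¹)
    starting material + free catalyst ⇌ free catalyst + intermediate (K3 = 0.784, k3 = 10100 M⁻¹ s⁻¹)
    reagent + target → over-reaction product A (k4 = 5.82 M⁻¹ s⁻¹)
    target → over-reaction product B (k5 = 3.98 × 10⁻⁵ s⁻¹)

all flasks: free catalyst 12 µM; second catalyst 2.7 mM; time 1.0 min
- elm: starting material 18 mM; reagent 21.6 mM; everything together at the start
- maple: starting material 18 mM (fed, over 25 s); reagent 21.6 mM; all else is in the flask from the start; the feed brings no volume worth counting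
- birch: starting material 18 mM; reagent 21.6 mM (fed, over 25 s); all else is in the flask from the start; the feed brings no volume worth counting

- the flask that comes out highest in amount of over-reaction product A, in percent of the starting material charged, or "all alike" when all lie within 1.5 percentage points (elm / maple / birch / all alike)
- over-reaction product A at the end, in percent of the starting material charged, elm
- over-reaction product A at the end, in percent of the starting material charged, maple
- over-reaction product A at the end, in percent of the starting material charged, birch

Starting material is the smaller charge, so I wrote its balance: it leaves by the catalysed step, which is pseudo-first-order in c(starting material) with a constant that fades as c(free catalyst) fades. The time integral of c(free catalyst) is 12 µM times that lifetime, and this integral times the forward constant 10100 M⁻¹ s⁻¹ is what I called the catalyst's reach, 1.30, the logarithm of how far the catalyst's whole life can thin out starting material present from the start, counting the forward step alone.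

For elm, reach gave 27.1% left by the forward step alone, so I reckoned that at most 72.9% could pass on, and the back step lowers that. Feeding starting material, as in maple, brought the mean portion in at mid-feed, when reach had faded to 0.408, so I expected 66.5% left, more than in elm, and less over-reaction product A. Feeding reagent, as in birch, leaves reach untouched, but the two later steps need reagent; their half-lives at elm's charges, 0.080 min for intermediate and 0.092 min for target, are shorter than the feed, so I expected a modest loss of over-reaction product A through delay. A larger charge of starting material leaves reach as it was, so its share left should hold. My order was elm, birch, maple, and I committed to no figure for over-reaction product A.

The forecast named elm, with 43% for elm, 29% for maple and 39% for birch, holding that “feeding the starting material wastes that window”.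

The flasks gave 43.0% in elm, 26.7% in maple and 38.9% in birch, so elm came out highest and the forecast stood within its tolerance.

Maple still held 67.9% of its starting material at 1.00 min, against 41.9% in elm. The death of free catalyst is the largest single effect in the gap between elm and maple: the gap of 16 percentage points shrinks to 3.4 points in the run without that step. A reach of 1.30 contains no charge of starting material, and the neighbour of maple charged with 45 mM of it ended with 68.5% of that charge left.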